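## Retrosynthetic overview

1. Target ⇐ late ortho-formylation and global deprotection; the C8 methyl group comes from a C8 ketone (methylenation, face-selective hydrogenation).
2. C9 quaternary centre and the C1=C10 alkene ⇐ two deconjugative α-alkylations of a bicyclic enone (arylmethyl bromide first, MeI second).
3. Rings A and B ⇐ formed together in one operation: intramolecular Diels–Alder reaction of a 6-alkenyl-4-methoxy-2-pyranone (ring A through the tether, ring B as the new carbocycle) with loss of CO2; the methoxydiene is the masked enone.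
4. Cycloaddition substrate ⇐ 4-methoxy-6-methyl-2-pyranone, allyl bromide and 3-methylbuta-1,2-diene (asymmetric reverse prenylation sets C3).
5. Arene ⇐ 3,5-dihydroxybenzyl alcohol (MOM protection, ortho-lithiation/hydroxymethylation, bromination).

Assumption: 4-methoxy-6-methyl-2H-pyran-2-one is bought; locants C1–C11 in the comments follow the drimane-type numbering of the target (C3 carbinol, C4 CMe2, C5 ring-fusion CH, C8 CHMe, C9 quaternary carbon, C10 alkene ring-fusion carbon, C11 benzylic CH2).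

## Route

Step 1
Reactants: 1 3,5-dihydroxybenzyl alcohol
Product: 2 1,3-bis(methoxymethoxy)-5-[(methoxymethoxy)methyl]benzene
Conditions: NaH, MOMCl, DMF, 0 °C to rt
Reagents that add atoms: chloromethyl methyl ether, COCCl
Why: Williamson etherification of both phenoxides and the alkoxide gives base-stable MOM protection that later directs lithiation; no stereocentre.

Step 2
Reactants: 2 1,3-bis(methoxymethoxy)-5-[(methoxymethoxy)methyl]benzene
Product: 3 [2,6-bis(methoxymethoxy)-4-[(methoxymethoxy)methyl]phenyl]methanol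
Conditions: n-BuLi, THF, 0 °C; paraformaldehyde, 0 °C to rt
Reagents that add atoms: formaldehyde (as paraformaldehyde), C=O
Why: Directed ortho-lithiation takes place at the ring position flanked by the two MOM ethers and the aryllithium is trapped by formaldehyde (hydroxymethylation); no stereocentre.

Step 3
Reactants: 3 [2,6-bis(methoxymethoxy)-4-[(methoxymethoxy)methyl]phenyl]methanol
Product: 4 2-(bromomethyl)-1,3-bis(methoxymethoxy)-5-[(methoxymethoxy)methyl]benzene
Conditions: CBr4, PPh3, CH2Cl2, 0 °C (used at once)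
Reagents that add atoms: carbon tetrabromide, BrC(Br)(Br)Br
Why: The Appel reaction converts the benzylic alcohol into the bromide under neutral conditions that spare the MOM acetals; no stereocentre.

Step 4
Reactants: 5 4-methoxy-6-methyl-2H-pyran-2-one; 6 allyl bromide
Product: 7 6-(but-3-en-1-yl)-4-methoxy-2H-pyran-2-one
Conditions: LiN(iPr)2, THF, −78 °C; then 6, −78 to −30 °C
Reagents that add atoms: none
Why: Lateral (vinylogous) lithiation of the 6-methyl group gives a stabilised dienolate that is C-alkylated by allyl bromide (SN2); no stereocentre.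

Step 5
Reactants: 7 6-(but-3-en-1-yl)-4-methoxy-2H-pyran-2-one
Product: 8 3-(4-methoxy-2-oxo-2H-pyran-6-yl)propanal
Conditions: OsO4 (cat.), NaIO4, 2,6-lutidine, dioxane–H2O, rt
Reagents that add atoms: sodium periodate, [Na+].[O-]I(=O)(=O)=O
Why: Lemieux–Johnson oxidation (catalytic dihydroxylation, periodate cleavage) cuts the isolated terminal alkene in preference to the conjugated pyranone double bonds; no stereocentre.

Step 6
Reactants: 8 3-(4-methoxy-2-oxo-2H-pyran-6-yl)propanal; 9 3-methylbuta-1,2-diene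
Product: 10 6-[(3S)-3-hydroxy-4,4-dimethylhex-5-en-1-yl]-4-methoxy-2H-pyran-2-one
Conditions: (+)-Ipc2BH [from (−)-α-pinene], 9, THF, −25 °C; then 8, Et2O, −78 °C; HOCH2CH2NH2 work-up
Reagents that add atoms: none
Why: Brown asymmetric allylboration with the B-prenyl borane made in the flask adds the 1,1-dimethylallyl group through a closed chair transition state with allylic transposition, the (−)-α-pinene-derived reagent attacking the re face of the aldehyde so that C3 is set as S.

Step 7
Reactants: 10 6-[(3S)-3-hydroxy-4,4-dimethylhex-5-en-1-yl]-4-methoxy-2H-pyran-2-one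
Product: 11 6-[(3S)-3-[(tert-butyldimethylsilyl)oxy]-4,4-dimethylhex-5-en-1-yl]-4-methoxy-2H-pyran-2-one
Conditions: TBSOTf, 2,6-lutidine, CH2Cl2, 0 °C
Reagents that add atoms: tert-butyldimethylsilyl trifluoromethanesulfonate, CC(C)(C)[Si](C)(C)OS(=O)(=O)C(F)(F)F
Why: Silylation with the silyl triflate protects the hindered neopentylic alcohol for the thermal and basic steps and makes it the largest tether substituent; no new stereocentre.

Step 8
Reactants: 11 6-[(3S)-3-[(tert-butyldimethylsilyl)oxy]-4,4-dimethylhex-5-en-1-yl]-4-methoxy-2H-pyran-2-one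
Product: 14 (4aR,6S)-6-[(tert-butyldimethylsilyl)oxy]-5,5-dimethyl-4,4a,5,6,7,8-hexahydronaphthalen-2(3H)-one, via bridged lactone 12 (not isolated), via methoxydiene 13 (not isolated)
Conditions: 1,2-dichlorobenzene (0.01 M), BHT, 200 °C, sealed tube; then oxalic acid, THF–H2O, rt
Reagents that add atoms: water, O
Why: Intramolecular Diels–Alder reaction of the 2-pyranone diene with the tethered vinyl group (four-atom tether, gem-dimethyl assistance) builds ring A and ring B at once, retro-Diels–Alder loss of CO2 gives the dienol ether and mild acid hydrolysis gives the enone; C5 is set in the cycloaddition by a chair-like tether with the C3 silyloxy group equatorial, which puts H-5 trans to it (only moderate selectivity expected, about 3:1, epimers separated at 14).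

Step 9
Reactants: 14 (4aR,6S)-6-[(tert-butyldimethylsilyl)oxy]-5,5-dimethyl-4,4a,5,6,7,8-hexahydronaphthalen-2(3H)-one; 4 2-(bromomethyl)-1,3-bis(methoxymethoxy)-5-[(methoxymethoxy)methyl]benzene
Product: 15 (4aR,6S)-1-{[2,6-bis(methoxymethoxy)-4-[(methoxymethoxy)methyl]phenyl]methyl}-6-[(tert-butyldimethylsilyl)oxy]-5,5-dimethyl-3,4,4a,5,6,7-hexahydronaphthalen-2(1H)-one (mixture at the new CH, which is re-enolised in step 10)
Conditions: KOtBu (1.05 equiv), t-BuOH–THF, 0 °C; then 4, 0 °C to rt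
Reagents that add atoms: none
Why: KOtBu gives the thermodynamic extended dienolate by γ-deprotonation at C1 (C5–H is not touched), and this is C-alkylated at the α-carbon C9 by the benzylic bromide (deconjugative α-alkylation), moving the alkene to C1=C10; C9 is not yet a fixed stereocentre.

Step 10
Reactants: 15 (4aR,6S)-1-{[2,6-bis(methoxymethoxy)-4-[(methoxymethoxy)methyl]phenyl]methyl}-6-[(tert-butyldimethylsilyl)oxy]-5,5-dimethyl-3,4,4a,5,6,7-hexahydronaphthalen-2(1H)-one
Product: 16 (1R,4aR,6S)-1-{[2,6-bis(methoxymethoxy)-4-[(methoxymethoxy)methyl]phenyl]methyl}-6-[(tert-butyldimethylsilyl)oxy]-1,5,5-trimethyl-3,4,4a,5,6,7-hexahydronaphthalen-2(1H)-one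
Conditions: KOtBu (1.5 equiv), t-BuOH–THF, 0 °C; MeI (2 equiv), 0 °C to rt
Reagents that add atoms: iodomethane, CI
Why: A second deconjugative α-alkylation of the same dienolate creates the C9 quaternary centre and locks the C1=C10 alkene; stereoelectronically controlled axial attack on the half-chair dienolate, anti to the C6 flap, puts the methyl group cis to the axial H-5 and leaves the arylmethyl group equatorial.

Step 11
Reactants: 16 (1R,4aR,6S)-1-{[2,6-bis(methoxymethoxy)-4-[(methoxymethoxy)methyl]phenyl]methyl}-6-[(tert-butyldimethylsilyl)oxy]-1,5,5-trimethyl-3,4,4a,5,6,7-hexahydronaphthalen-2(1H)-one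
Product: 17 (1S,4aR,6S)-1-{[2,6-bis(methoxymethoxy)-4-[(methoxymethoxy)methyl]phenyl]methyl}-6-[(tert-butyldimethylsilyl)oxy]-1,5,5-trimethyl-2-methylidene-1,2,3,4,4a,5,6,7-octahydronaphthalene
Conditions: Ph3PCH3Br, KOtBu, toluene, 100 °C
Reagents that add atoms: methyltriphenylphosphonium bromide, C[P+](c1ccccc1)(c1ccccc1)c1ccccc1.[Br-]
Why: Wittig methylenation with the ylide at elevated temperature converts the hindered, non-conjugated C8 ketone into the exocyclic alkene; no stereocentre changes.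

Step 12
Reactants: 17 (1S,4aR,6S)-1-{[2,6-bis(methoxymethoxy)-4-[(methoxymethoxy)methyl]phenyl]methyl}-6-[(tert-butyldimethylsilyl)oxy]-1,5,5-trimethyl-2-methylidene-1,2,3,4,4a,5,6,7-octahydronaphthalene
Product: 18 (1S,2R,4aR,6S)-1-{[2,6-bis(methoxymethoxy)-4-[(methoxymethoxy)methyl]phenyl]methyl}-6-[(tert-butyldimethylsilyl)oxy]-1,2,5,5-tetramethyl-1,2,3,4,4a,5,6,7-octahydronaphthalene
Conditions: H2 (3 atm), RhCl(PPh3)3 (10 mol%), benzene, 40 °C
Reagents that add atoms: none
Why: Homogeneous hydrogenation with RhCl(PPh3)3 reduces only the 1,1-disubstituted exocyclic alkene and not the hindered trisubstituted C1=C10 alkene, and delivers hydrogen to the face opposite the axial C9 methyl group so that the C8 methyl group ends equatorial and cis to it (8R).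

Step 13
Reactants: 18 (1S,2R,4aR,6S)-1-{[2,6-bis(methoxymethoxy)-4-[(methoxymethoxy)methyl]phenyl]methyl}-6-[(tert-butyldimethylsilyl)oxy]-1,2,5,5-tetramethyl-1,2,3,4,4a,5,6,7-octahydronaphthalene
Product: 19 3-{[(1S,2R,4aR,6S)-6-[(tert-butyldimethylsilyl)oxy]-1,2,5,5-tetramethyl-1,2,3,4,4a,5,6,7-octahydronaphthalen-1-yl]methyl}-2,4-bis(methoxymethoxy)-6-[(methoxymethoxy)methyl]benzaldehyde
Conditions: n-BuLi, TMEDA, THF, −78 to 0 °C; DMF, −78 °C to rt
Reagents that add atoms: N,N-dimethylformamide, CN(C)C=O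
Why: Directed ortho-metalation between a MOM ether and the MOM-protected hydroxymethyl group, then DMF quench, installs the aldehyde; the two open ring positions are equivalent by symmetry, so one product forms and no stereocentre is touched.

Step 14
Reactants: 19 3-{[(1S,2R,4aR,6S)-6-[(tert-butyldimethylsilyl)oxy]-1,2,5,5-tetramethyl-1,2,3,4,4a,5,6,7-octahydronaphthalen-1-yl]methyl}-2,4-bis(methoxymethoxy)-6-[(methoxymethoxy)methyl]benzaldehyde
Product: 20 2,4-dihydroxy-6-(hydroxymethyl)-3-{[(1S,2R,4aR,6S)-6-hydroxy-1,2,5,5-tetramethyl-1,2,3,4,4a,5,6,7-octahydronaphthalen-1-yl]methyl}benzaldehyde (target)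
Conditions: 3 M HCl, THF–H2O, 40 °C
Reagents that add atoms: none
Why: Aqueous acid hydrolyses the three MOM acetals and the silyl ether in one operation (aqueous medium avoids acetal formation at the hydroxy-aldehyde); the stereocentres are not affected.

## Compound list

1 | 3,5-dihydroxybenzyl alcohol | OCc1cc(O)cc(O)c1 | starting material
2 | 1,3-bis(methoxymethoxy)-5-[(methoxymethoxy)methyl]benzene | COCOCc1cc(OCOC)cc(OCOC)c1 | intermediate
3 | [2,6-bis(methoxymethoxy)-4-[(methoxymethoxy)methyl]phenyl]methanol | OCc1c(OCOC)cc(COCOC)cc1OCOC | intermediate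
4 | 2-(bromomethyl)-1,3-bis(methoxymethoxy)-5-[(methoxymethoxy)methyl]benzene | BrCc1c(OCOC)cc(COCOC)cc1OCOC | intermediate
5 | 4-methoxy-6-methyl-2H-pyran-2-one | COC1=CC(=O)OC(C)=C1 | starting material
6 | allyl bromide | C=CCBr | starting material
7 | 6-(but-3-en-1-yl)-4-methoxy-2H-pyran-2-one | C=CCCC1=CC(OC)=CC(=O)O1 | intermediate
8 | 3-(4-methoxy-2-oxo-2H-pyran-6-yl)propanal | O=CCCC1=CC(OC)=CC(=O)O1 | intermediate
9 | 3-methylbuta-1,2-diene | CC(C)=C=C | starting material
10 | 6-[(3S)-3-hydroxy-4,4-dimethylhex-5-en-1-yl]-4-methoxy-2H-pyran-2-one | C=CC(C)(C)[C@@H](O)CCC1=CC(OC)=CC(=O)O1 | intermediate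
11 | 6-[(3S)-3-[(tert-butyldimethylsilyl)oxy]-4,4-dimethylhex-5-en-1-yl]-4-methoxy-2H-pyran-2-one | C=CC(C)(C)[C@@H](O[Si](C)(C)C(C)(C)C)CCC1=CC(OC)=CC(=O)O1 | intermediate
12 | bridged lactone: 2-oxabicyclo[2.2.2]oct-5-en-3-one cycloadduct of 11 with ring A closed (C5–C10 and C6–C7 bonds formed; C3 and C5 as in 14; bridge orientation not defined) | COC1=CC23CC[C@H](O[Si](C)(C)C(C)(C)C)C(C)(C)[C@@H]2CC1C(=O)O3 | intermediate
13 | methoxydiene: (4aR,6S)-6-[(tert-butyldimethylsilyl)oxy]-2-methoxy-5,5-dimethyl-4,4a,5,6,7,8-hexahydronaphthalene | COC1=CC[C@H]2C(C)(C)[C@@H](O[Si](C)(C)C(C)(C)C)CCC2=C1 | intermediate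
14 | (4aR,6S)-6-[(tert-butyldimethylsilyl)oxy]-5,5-dimethyl-4,4a,5,6,7,8-hexahydronaphthalen-2(3H)-one | O=C1CC[C@H]2C(C)(C)[C@@H](O[Si](C)(C)C(C)(C)C)CCC2=C1 | intermediate
15 | (4aR,6S)-1-{[2,6-bis(methoxymethoxy)-4-[(methoxymethoxy)methyl]phenyl]methyl}-6-[(tert-butyldimethylsilyl)oxy]-5,5-dimethyl-3,4,4a,5,6,7-hexahydronaphthalen-2(1H)-one (C1 of the ring system not defined) | O=C1CC[C@@H]2C(=CC[C@H](O[Si](C)(C)C(C)(C)C)C2(C)C)C1Cc1c(OCOC)cc(COCOC)cc1OCOC | intermediate
16 | (1R,4aR,6S)-1-{[2,6-bis(methoxymethoxy)-4-[(methoxymethoxy)methyl]phenyl]methyl}-6-[(tert-butyldimethylsilyl)oxy]-1,5,5-trimethyl-3,4,4a,5,6,7-hexahydronaphthalen-2(1H)-one | O=C1CC[C@@H]2C(=CC[C@H](O[Si](C)(C)C(C)(C)C)C2(C)C)[C@@]1(C)Cc1c(OCOC)cc(COCOC)cc1OCOC | intermediate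
17 | (1S,4aR,6S)-1-{[2,6-bis(methoxymethoxy)-4-[(methoxymethoxy)methyl]phenyl]methyl}-6-[(tert-butyldimethylsilyl)oxy]-1,5,5-trimethyl-2-methylidene-1,2,3,4,4a,5,6,7-octahydronaphthalene | C=C1CC[C@@H]2C(=CC[C@H](O[Si](C)(C)C(C)(C)C)C2(C)C)[C@@]1(C)Cc1c(OCOC)cc(COCOC)cc1OCOC | intermediate
18 | (1S,2R,4aR,6S)-1-{[2,6-bis(methoxymethoxy)-4-[(methoxymethoxy)methyl]phenyl]methyl}-6-[(tert-butyldimethylsilyl)oxy]-1,2,5,5-tetramethyl-1,2,3,4,4a,5,6,7-octahydronaphthalene | C[C@@H]1CC[C@@H]2C(=CC[C@H](O[Si](C)(C)C(C)(C)C)C2(C)C)[C@@]1(C)Cc1c(OCOC)cc(COCOC)cc1OCOC | intermediate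
19 | 3-{[(1S,2R,4aR,6S)-6-[(tert-butyldimethylsilyl)oxy]-1,2,5,5-tetramethyl-1,2,3,4,4a,5,6,7-octahydronaphthalen-1-yl]methyl}-2,4-bis(methoxymethoxy)-6-[(methoxymethoxy)methyl]benzaldehyde | C[C@@H]1CC[C@@H]2C(=CC[C@H](O[Si](C)(C)C(C)(C)C)C2(C)C)[C@@]1(C)Cc1c(OCOC)cc(COCOC)c(C=O)c1OCOC | intermediate
20 | 2,4-dihydroxy-6-(hydroxymethyl)-3-{[(1S,2R,4aR,6S)-6-hydroxy-1,2,5,5-tetramethyl-1,2,3,4,4a,5,6,7-octahydronaphthalen-1-yl]methyl}benzaldehyde | C[C@@H]1CC[C@@H]2C(=CC[C@H](O)C2(C)C)[C@@]1(C)Cc1c(O)cc(CO)c(C=O)c1O | target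

## Step count and risks

Total steps: 14. Longest linear sequence: 11 steps (steps 4 to 14, from pyranone 5); the arylmethyl bromide 4 is made in 3 steps and joins at step 9.

Step 8 is the most likely to fail. The dienophile is an unactivated vinyl group on a quaternary carbon, the pyranone is electron-rich, and C5 is controlled only by the remote C3 substituent. The fallback sets out from aldehyde 8 and comes back at enone 14; it uses an alkyne so that the cycloaddition ends in irreversible aromatisation, and unmasks the enone by dissolving-metal reduction. Zinc-mediated addition of 3-chloro-3-methylbut-1-yne to 8 gives racemic 6-(3-hydroxy-4,4-dimethylhex-5-yn-1-yl)-4-methoxy-2H-pyran-2-one F1. Dess–Martin oxidation gives 6-(4,4-dimethyl-3-oxohex-5-yn-1-yl)-4-methoxy-2H-pyran-2-one F2, and (R)-Me-CBS/catecholborane reduction gives 6-[(3S)-3-hydroxy-4,4-dimethylhex-5-yn-1-yl]-4-methoxy-2H-pyran-2-one F3. TBSOTf gives 6-[(3S)-3-[(tert-butyldimethylsilyl)oxy]-4,4-dimethylhex-5-yn-1-yl]-4-methoxy-2H-pyran-2-one F4. Heating F4 in toluene at 150 °C (pyranone–alkyne Diels–Alder, loss of CO2) gives tert-butyl{[(2S)-6-methoxy-1,1-dimethyl-1,2,3,4-tetrahydronaphthalen-2-yl]oxy}dimethylsilane F5. Birch reduction (Li, NH3, t-BuOH) gives tert-butyl{[(2S)-6-methoxy-1,1-dimethyl-1,2,3,4,5,8-hexahydronaphthalen-2-yl]oxy}dimethylsilane F6. Oxalic acid and then NaOMe give 14, with C5 fixed on conjugation and the epimers separated as before.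

Step 10 is the second risk: the facial selectivity of the quaternising methylation rests on a stereoelectronic argument, and over-methylation at C7 is possible. The fallback sets out from 14 and comes back at 16; it reverses the order of the two alkylations, for the case that the second electrophile is found to enter trans to H-5. KOtBu and one equivalent of MeI give (4aR,6S)-6-[(tert-butyldimethylsilyl)oxy]-1,5,5-trimethyl-4,4a,5,6,7,8-hexahydronaphthalen-2(3H)-one F7. The second deconjugative alkylation is then run with bromide 4, so that the arylmethyl group takes the face that methyl took before.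

Step 13 is the third risk: n-BuLi may deprotonate the benzylic CH2OMOM position instead of the ring, with a 1,2-Wittig shift. The fallback sets out from 18 and comes back at 20; it drops the lithiation and formylates the free phenol last. Aqueous HCl converts 18 into 2-{[(1S,2R,4aR,6S)-6-hydroxy-1,2,5,5-tetramethyl-1,2,3,4,4a,5,6,7-octahydronaphthalen-1-yl]methyl}-5-(hydroxymethyl)benzene-1,3-diol F8. Magnesium-mediated ortho-formylation (MgCl2, Et3N, paraformaldehyde, MeCN, reflux) then places the aldehyde next to a phenol; the two free ortho positions are equivalent.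

## Further compounds

F1 | step 8 | 6-(3-hydroxy-4,4-dimethylhex-5-yn-1-yl)-4-methoxy-2H-pyran-2-one (racemic) | C#CC(C)(C)C(O)CCC1=CC(OC)=CC(=O)O1
F2 | step 8 | 6-(4,4-dimethyl-3-oxohex-5-yn-1-yl)-4-methoxy-2H-pyran-2-one | C#CC(C)(C)C(=O)CCC1=CC(OC)=CC(=O)O1
F3 | step 8 | 6-[(3S)-3-hydroxy-4,4-dimethylhex-5-yn-1-yl]-4-methoxy-2H-pyran-2-one | C#CC(C)(C)[C@@H](O)CCC1=CC(OC)=CC(=O)O1
F4 | step 8 | 6-[(3S)-3-[(tert-butyldimethylsilyl)oxy]-4,4-dimethylhex-5-yn-1-yl]-4-methoxy-2H-pyran-2-one | C#CC(C)(C)[C@@H](O[Si](C)(C)C(C)(C)C)CCC1=CC(OC)=CC(=O)O1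
F5 | step 8 | tert-butyl{[(2S)-6-methoxy-1,1-dimethyl-1,2,3,4-tetrahydronaphthalen-2-yl]oxy}dimethylsilane | COc1ccc2c(c1)CC[C@H](O[Si](C)(C)C(C)(C)C)C2(C)C
F6 | step 8 | tert-butyl{[(2S)-6-methoxy-1,1-dimethyl-1,2,3,4,5,8-hexahydronaphthalen-2-yl]oxy}dimethylsilane | COC1=CCC2=C(C1)CC[C@H](O[Si](C)(C)C(C)(C)C)C2(C)C
F7 | step 10 | (4aR,6S)-6-[(tert-butyldimethylsilyl)oxy]-1,5,5-trimethyl-4,4a,5,6,7,8-hexahydronaphthalen-2(3H)-one | O=C1CC[C@H]2C(C)(C)[C@@H](O[Si](C)(C)C(C)(C)C)CCC2=C1C
F8 | step 13 | 2-{[(1S,2R,4aR,6S)-6-hydroxy-1,2,5,5-tetramethyl-1,2,3,4,4a,5,6,7-octahydronaphthalen-1-yl]methyl}-5-(hydroxymethyl)benzene-1,3-diol | C[C@@H]1CC[C@@H]2C(=CC[C@H](O)C2(C)C)[C@@]1(C)Cc1c(O)cc(CO)cc1O
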